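**Plan**
- Retrosynthesis: the 5-OH is masked as a benzyl ether, and the flavonol is read as the enol of a chromane-3,4-dione, the twofold oxidised form of a flavan-3,4-diol. The cuts then follow in this order: C3–C4 of ring C (pinacol, to an aryl/alkyl dialdehyde), O1–C2 (phenoxide plus α-bromo arylacetate), C4–C4a (ortho-formylation).
- Enabling feature: C3 (bearing OH) and C4 (the carbonyl) are neighbouring oxygenated carbons of ring C, and C2 keeps one H. Two aldehyde carbons of like polarity can therefore be joined reductively, and the diol can be oxidised and enolised to the 3-hydroxy-γ-pyranone.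
- Forward: ring A is prepared as a phenol (Baeyer–Villiger exchanges CHO for O-benzyl), formylated, and joined to the ring B unit through O1–C2. After adjustment to the dialdehyde, SmI2 closes ring C at C3–C4; oxidation and debenzylation finish the synthesis.
- Stereochemistry: the target has no stereocentre. C2, C3 and C4 of the racemic intermediates are transient and vanish in the oxidation/enolisation.

Key step: step 11

Remark: every chiral intermediate is racemic and drawn as one enantiomer; the relative configuration given for 16 and 17 is the expected major one and has no bearing on the target.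
Remark: lithium, magnesium, aluminium and samarium salts of numbered compounds are treated as forms of those compounds.

Step 1
Reactants: 1 3-hydroxy-4,5-dimethoxybenzaldehyde
Product: 2 3,4-dimethoxy-5-(methoxymethoxy)benzaldehyde
Conditions: MOMCl, i-Pr2NEt, CH2Cl2, 0 °C to rt
Reagents that add atoms: chloromethyl methyl ether (MOMCl), COCCl
Why: Williamson-type O-alkylation of the phenol gives an acetal ether that survives peracid, carbonate and benzylation and is later removed by acid that spares a benzyl ether.

Step 2
Reactants: 2 3,4-dimethoxy-5-(methoxymethoxy)benzaldehyde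
Product: 4 3,4-dimethoxy-5-(methoxymethoxy)phenol, via aryl formate 3 (not isolated)
Conditions: mCPBA, CH2Cl2, 0 °C to rt; then K2CO3 (cat.), MeOH, rt
Reagents that add atoms: meta-chloroperoxybenzoic acid (mCPBA), O=C(OO)c1cccc(Cl)c1
Why: Baeyer–Villiger (Dakin-type) oxidation, in which the electron-rich trialkoxyaryl group migrates in the Criegee adduct to give the formate, followed by mild transesterification that frees the phenol without touching the MOM ether.

Step 3
Reactants: 4 3,4-dimethoxy-5-(methoxymethoxy)phenol
Product: 5 5-(benzyloxy)-1,2-dimethoxy-3-(methoxymethoxy)benzene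
Conditions: BnBr, K2CO3, DMF, rt
Reagents that add atoms: benzyl bromide, BrCc1ccccc1
Why: Williamson etherification of the only free phenol installs the group that protects the future O5 until the last step.

Step 4
Reactants: 5 5-(benzyloxy)-1,2-dimethoxy-3-(methoxymethoxy)benzene
Product: 6 5-(benzyloxy)-2,3-dimethoxyphenol
Conditions: HCl (conc., cat.), MeOH, 50 °C
Reagents that add atoms: none
Why: Acid-catalysed acetal exchange removes the MOM group as dimethoxymethane, while benzyl and methyl aryl ethers are inert.

Step 5
Reactants: 6 5-(benzyloxy)-2,3-dimethoxyphenol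
Product: 8 6-(benzyloxy)-2-hydroxy-3,4-dimethoxybenzaldehyde, via hydroxymethylphenol 7 (not isolated)
Conditions: MgCl2, Et3N, (CH2O)n, THF, reflux; aq. HCl work-up
Reagents that add atoms: paraformaldehyde (as formaldehyde), C=O
Why: Casnati–Skattebøl ortho-formylation: the magnesium phenoxide delivers formaldehyde to the only free ortho position (the other carries OMe), and the hydroxymethyl intermediate is oxidised by a second formaldehyde through an Oppenauer-type hydride transfer.

Step 6
Reactants: 9 3,4,5-trimethoxyphenylacetic acid
Product: 10 methyl 2-(3,4,5-trimethoxyphenyl)acetate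
Conditions: MeOH, H2SO4 (cat.), reflux
Reagents that add atoms: methanol, CO
Why: Fischer esterification driven by the excess of methanol.

Step 7
Reactants: 10 methyl 2-(3,4,5-trimethoxyphenyl)acetate
Product: 12 methyl 2-bromo-2-(3,4,5-trimethoxyphenyl)acetate (racemic), via silyl ketene acetal 11 (not isolated)
Conditions: LiN(SiMe3)2, THF, −78 °C; Me3SiCl; then NBS, −78 to 0 °C
Reagents that add atoms: N-bromosuccinimide (NBS), O=C1CCC(=O)N1Br
Why: α-Bromination of an ester through its silyl ketene acetal, whose nucleophilic α-carbon should take up bromine from NBS far faster than the trimethoxyarene ring and without dibromination.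

Step 8
Reactants: 8 6-(benzyloxy)-2-hydroxy-3,4-dimethoxybenzaldehyde; 12 methyl 2-bromo-2-(3,4,5-trimethoxyphenyl)acetate (racemic)
Product: 13 methyl 2-[3-(benzyloxy)-2-formyl-5,6-dimethoxyphenoxy]-2-(3,4,5-trimethoxyphenyl)acetate (racemic)
Conditions: K2CO3, DMF, rt
Reagents that add atoms: none
Why: Williamson etherification (SN2 displacement at the benzylic α-bromo ester by the phenoxide) forms O1–C2; the weak carbonate base at room temperature and the electron-rich, doubly ortho-flanked aldehyde should keep the product from intramolecular aldol cyclisation.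

Step 9
Reactants: 13 methyl 2-[3-(benzyloxy)-2-formyl-5,6-dimethoxyphenoxy]-2-(3,4,5-trimethoxyphenyl)acetate (racemic)
Product: 14 2-[3-(benzyloxy)-2-(hydroxymethyl)-5,6-dimethoxyphenoxy]-2-(3,4,5-trimethoxyphenyl)ethan-1-ol (racemic)
Conditions: LiAlH4, THF, 0 °C
Reagents that add atoms: none
Why: Hydride reduction takes the ester and the aldehyde to primary alcohols, bringing the two carbons to be coupled to one oxidation level without affecting the aryl ethers.

Step 10
Reactants: 14 2-[3-(benzyloxy)-2-(hydroxymethyl)-5,6-dimethoxyphenoxy]-2-(3,4,5-trimethoxyphenyl)ethan-1-ol (racemic)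
Product: 15 6-(benzyloxy)-3,4-dimethoxy-2-[2-oxo-1-(3,4,5-trimethoxyphenyl)ethoxy]benzaldehyde (racemic)
Conditions: Dess–Martin periodinane, pyridine, CH2Cl2, 0 °C to rt; used at once without chromatography
Reagents that add atoms: none
Why: Dess–Martin oxidation converts both primary alcohols to aldehydes under near-neutral, amine-buffered conditions that should avoid enolisation of the α-aryl-α-aryloxy aldehyde.

Step 11
Reactants: 15 6-(benzyloxy)-3,4-dimethoxy-2-[2-oxo-1-(3,4,5-trimethoxyphenyl)ethoxy]benzaldehyde (racemic)
Product: 16 rac-(2R,3S,4S)-5-(benzyloxy)-7,8-dimethoxy-2-(3,4,5-trimethoxyphenyl)chromane-3,4-diol (2,3-trans-3,4-cis)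
Conditions: SmI2 (2.5 equiv), t-BuOH, THF, −78 °C to rt, slow addition of 15 at 0.01 M; aq. NaHCO3 work-up
Reagents that add atoms: none
Why: SmI2 transfers one electron to the more easily reduced aromatic aldehyde (C4), the samarium-bound ketyl radical adds to the samarium-coordinated aliphatic aldehyde carbon (C3), and a second electron with protonation by t-BuOH completes the diol. The closest known reaction type is the SmI2-mediated intramolecular pinacol coupling of 1,6-dialdehydes to six-membered cis-diols. Ring C closes by a 6-exo-trig radical addition to the C=O bond, the accepting oxygen staying outside the ring. C3 and C4 should be set cis because both oxygens bridge one oxophilic trivalent samarium centre in a chair-like transition state, and C3 should be set trans to the existing C2 centre because the 2-aryl group lies pseudo-equatorial and the forming C3–O bond avoids it. The step needs chemoselectivity rather than diastereoselectivity: ketyl formation at the aryl aldehyde and cyclisation must outrun β-loss of the aryloxide from the aliphatic carbonyl, simple reduction and bimolecular coupling, which the lower reduction potential of the aryl aldehyde, its two flanking ortho substituents, HMPA-free conditions, low temperature and slow addition at high dilution should secure. All three stereocentres are erased in step 12, so a diastereomer mixture can be carried forward.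

Step 12
Reactants: 16 rac-(2R,3S,4S)-5-(benzyloxy)-7,8-dimethoxy-2-(3,4,5-trimethoxyphenyl)chromane-3,4-diol
Product: 19 5-(benzyloxy)-3-hydroxy-7,8-dimethoxy-2-(3,4,5-trimethoxyphenyl)-4H-chromen-4-one, via dihydroflavonol 17 (not isolated), via chromane-3,4-dione 18 (not isolated)
Conditions: IBX (2.5 equiv), DMSO, rt; aq. NaHCO3 work-up
Reagents that add atoms: none
Why: IBX oxidation of a 1,2-diol to the 1,2-dione without C–C cleavage (benzylic C4–OH first, then the α-ketol), after which the acidic C2–H allows enolisation to the conjugated, hydrogen-bonded 3-hydroxy-γ-pyranone.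

Step 13
Reactants: 19 5-(benzyloxy)-3-hydroxy-7,8-dimethoxy-2-(3,4,5-trimethoxyphenyl)-4H-chromen-4-one
Product: 20 3,5-dihydroxy-7,8-dimethoxy-2-(3,4,5-trimethoxyphenyl)-4H-chromen-4-one (3,5-dihydroxy-7,8,3',4',5'-pentamethoxyflavone)
Conditions: H2 (1 atm), Pd/C, EtOAc–MeOH, rt
Reagents that add atoms: none
Why: Catalytic hydrogenolysis of the aryl benzyl ether over Pd/C, under which the C2=C3 bond, being part of the conjugated γ-pyranone, and the methyl ethers should not react.

**Compound list**
1 | 3-hydroxy-4,5-dimethoxybenzaldehyde | COc1cc(C=O)cc(O)c1OC | starting material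
2 | 3,4-dimethoxy-5-(methoxymethoxy)benzaldehyde | COCOc1cc(C=O)cc(OC)c1OC | intermediate
3 | 3,4-dimethoxy-5-(methoxymethoxy)phenyl formate | COCOc1cc(OC=O)cc(OC)c1OC | intermediate
4 | 3,4-dimethoxy-5-(methoxymethoxy)phenol | COCOc1cc(O)cc(OC)c1OC | intermediate
5 | 5-(benzyloxy)-1,2-dimethoxy-3-(methoxymethoxy)benzene | COCOc1cc(OCc2ccccc2)cc(OC)c1OC | intermediate
6 | 5-(benzyloxy)-2,3-dimethoxyphenol | COc1cc(OCc2ccccc2)cc(O)c1OC | intermediate
7 | 3-(benzyloxy)-2-(hydroxymethyl)-5,6-dimethoxyphenol | COc1cc(OCc2ccccc2)c(CO)c(O)c1OC | intermediate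
8 | 6-(benzyloxy)-2-hydroxy-3,4-dimethoxybenzaldehyde | COc1cc(OCc2ccccc2)c(C=O)c(O)c1OC | intermediate
9 | 3,4,5-trimethoxyphenylacetic acid | COc1cc(CC(=O)O)cc(OC)c1OC | starting material
10 | methyl 2-(3,4,5-trimethoxyphenyl)acetate | COC(=O)Cc1cc(OC)c(OC)c(OC)c1 | intermediate
11 | 1-methoxy-1-(trimethylsilyloxy)-2-(3,4,5-trimethoxyphenyl)ethene (E/Z mixture) | COC(O[Si](C)(C)C)=Cc1cc(OC)c(OC)c(OC)c1 | intermediate
12 | methyl 2-bromo-2-(3,4,5-trimethoxyphenyl)acetate (racemic) | COC(=O)C(Br)c1cc(OC)c(OC)c(OC)c1 | intermediate
13 | methyl 2-[3-(benzyloxy)-2-formyl-5,6-dimethoxyphenoxy]-2-(3,4,5-trimethoxyphenyl)acetate (racemic) | COC(=O)C(Oc1c(C=O)c(OCc2ccccc2)cc(OC)c1OC)c1cc(OC)c(OC)c(OC)c1 | intermediate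
14 | 2-[3-(benzyloxy)-2-(hydroxymethyl)-5,6-dimethoxyphenoxy]-2-(3,4,5-trimethoxyphenyl)ethan-1-ol (racemic) | OCC(Oc1c(CO)c(OCc2ccccc2)cc(OC)c1OC)c1cc(OC)c(OC)c(OC)c1 | intermediate
15 | 6-(benzyloxy)-3,4-dimethoxy-2-[2-oxo-1-(3,4,5-trimethoxyphenyl)ethoxy]benzaldehyde (racemic) | O=CC(Oc1c(C=O)c(OCc2ccccc2)cc(OC)c1OC)c1cc(OC)c(OC)c(OC)c1 | intermediate
16 | rac-(2R,3S,4S)-5-(benzyloxy)-7,8-dimethoxy-2-(3,4,5-trimethoxyphenyl)chromane-3,4-diol (2,3-trans-3,4-cis) | COc1cc([C@@H]2[C@@H](O)[C@@H](O)c3c(OCc4ccccc4)cc(OC)c(OC)c3O2)cc(OC)c1OC | intermediate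
17 | rac-(2R,3R)-5-(benzyloxy)-3-hydroxy-7,8-dimethoxy-2-(3,4,5-trimethoxyphenyl)chroman-4-one (2,3-trans) | COc1cc([C@@H]2[C@@H](O)C(=O)c3c(OCc4ccccc4)cc(OC)c(OC)c3O2)cc(OC)c1OC | intermediate
18 | 5-(benzyloxy)-7,8-dimethoxy-2-(3,4,5-trimethoxyphenyl)chromane-3,4-dione (racemic) | COc1cc(C2Oc3c(OC)c(OC)cc(OCc4ccccc4)c3C(=O)C2=O)cc(OC)c1OC | intermediate
19 | 5-(benzyloxy)-3-hydroxy-7,8-dimethoxy-2-(3,4,5-trimethoxyphenyl)-4H-chromen-4-one | COc1cc(-c2oc3c(OC)c(OC)cc(OCc4ccccc4)c3c(=O)c2O)cc(OC)c1OC | intermediate
20 | 3,5-dihydroxy-7,8-dimethoxy-2-(3,4,5-trimethoxyphenyl)-4H-chromen-4-one | COc1cc(-c2oc3c(OC)c(OC)cc(O)c3c(=O)c2O)cc(OC)c1OC | target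

**Step count**
Total: 13 steps. Longest linear sequence: 11 steps (steps 1–5 and 8–13); steps 6–7 are a two-step side branch.

**Steps most likely to fail**

Step 11. The aliphatic carbonyl may be reduced in competition, with reductive loss of the α-aryloxy group. The aryl ketyl may also be reduced further to the benzylic alcohol or couple bimolecularly before it cyclises. The fallback makes the same C3–C4 bond by a two-electron pathway and sets out from 8. Hydroboration of commercial 5-ethynyl-1,2,3-trimethoxybenzene with catecholborane would give the catechol styrylboronate F1, which water hydrolyses to (E)-[2-(3,4,5-trimethoxyphenyl)ethenyl]boronic acid F2. Heating 8 with F2 and catalytic dibenzylamine in dioxane at 90 °C should bring about a Petasis-type transfer of the styryl group to the aldehyde carbon, loss of the amine to an ortho-quinone methide and oxa-6π electrocyclisation, giving the 2-aryl-2H-chromene F3. Upjohn dihydroxylation of F3 (OsO4 cat., N-methylmorpholine N-oxide, acetone–water) on the face away from the 2-aryl group would give the 2,3-trans-3,4-cis diol, and the route is rejoined at 16.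

Step 10. The α-aryl-α-aryloxy aldehyde may enolise during oxidation or work-up and add to the neighbouring formyl group in an intramolecular aldol reaction. Alternatively, the mono-oxidised hydroxy aldehyde may close to a lactol that is oxidised further. The fallback reaches the dialdehyde by controlled reduction instead of over-reduction and re-oxidation, and sets out from 13. Ethylene glycol with catalytic TsOH in toluene under water removal would give the dioxolane-protected ester F4. Treatment with i-Bu2AlH in CH2Cl2 at −78 °C should stop at the aldehyde level through the chelated aluminium hemiacetal and give the dioxolane aldehyde F5. Pyridinium tosylate in wet acetone at rt would then open the very acid-labile electron-rich aryl acetal, and the route is rejoined at 15, used directly in step 11.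

Step 12. Excess pentavalent iodine may over-oxidise the electron-rich enol of the flavonol, or the glycol C–C bond may be cleaved, so that the one-flask double oxidation does not stop cleanly at the flavonol. The fallback separates the two events and sets out from 16. Activated MnO2 in CH2Cl2 at rt should oxidise only the benzylic C4–OH, so that the dihydroflavonol 17 is isolated. Dehydrogenation with I2 and KOAc in hot AcOH (α-iodination of the enol and loss of HI) would then give the flavonol, and the route is rejoined at 19. No compound outside the list arises (F0).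

**Further compounds**
F1 | step 11 | (E)-2-[2-(3,4,5-trimethoxyphenyl)ethenyl]-1,3,2-benzodioxaborole | COc1cc(/C=C/B2Oc3ccccc3O2)cc(OC)c1OC
F2 | step 11 | (E)-[2-(3,4,5-trimethoxyphenyl)ethenyl]boronic acid | COc1cc(/C=C/B(O)O)cc(OC)c1OC
F3 | step 11 | 5-(benzyloxy)-7,8-dimethoxy-2-(3,4,5-trimethoxyphenyl)-2H-chromene (racemic) | COc1cc(C2C=Cc3c(OCc4ccccc4)cc(OC)c(OC)c3O2)cc(OC)c1OC
F4 | step 10 | methyl 2-[3-(benzyloxy)-2-(1,3-dioxolan-2-yl)-5,6-dimethoxyphenoxy]-2-(3,4,5-trimethoxyphenyl)acetate (racemic) | COC(=O)C(Oc1c(C2OCCO2)c(OCc2ccccc2)cc(OC)c1OC)c1cc(OC)c(OC)c(OC)c1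
F5 | step 10 | 2-[3-(benzyloxy)-2-(1,3-dioxolan-2-yl)-5,6-dimethoxyphenoxy]-2-(3,4,5-trimethoxyphenyl)acetaldehyde (racemic) | O=CC(Oc1c(C2OCCO2)c(OCc2ccccc2)cc(OC)c1OC)c1cc(OC)c(OC)c(OC)c1
F0 | step 12 | none | none
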